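**Plan**

1. Numbering: C1–C15 along the chain (C1 = alkyne CH; the ring oxygen bridges C9 and C13). Retrosynthetic cuts, in order: the O-acetyl and C-silyl groups; C12–Br together with O–C13 (bromoetherification of a (12E)-alkene by the C9 hydroxyl); C7–C8 (aldol); finally O–C9 and C10–C11 in one event.
2. Enabling feature: in the oxane ring O–C9–C10(Cl)–C11–C12(Br)–C13(Et) the trans Br/O pair at C12/C13 is the anti adduct of an (E)-C12=C13 alkene. With it opened, O=C9–C10(Cl)–C11–C12=C13 is a 2-chloro-γ,δ-unsaturated ketone, the Claisen retron. The ring oxygen is the oxygen of pent-1-en-3-ol: it adds to a 1-chloroalkyne (O–C9), leaves C13 in the [3,3] shift that makes C10–C11, and returns to C13 when the ring closes.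
3. Forward order: C1–C7 chloroaldehyde (steps 1–4); C8–C15 chloroketone by the alkoxylation/Claisen cascade (steps 5–6); aldol union (7); syn reduction (8); the oxane ring closes last, 6-endo (9); acetylation and desilylation (10–11).
4. Stereochemistry: C10 by 1,3-chirality transfer from (S)-pent-1-en-3-ol; C6 by organocatalytic α-chlorination; C7 by Cornforth-type aldol addition; C9 by Narasaka–Prasad 1,3-syn reduction; C12/C13 by anti addition through a chair with the C9 chain equatorial.

Key step: step 6

Assumption: (S)-pent-1-en-3-ol (single enantiomer) and prop-1-ynylmagnesium bromide (THF solution) are treated as purchasable.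

**Route**

Step 1
Reactants: 1 ethynyltriisopropylsilane; 2 prop-2-enal (acrolein)
Product: 4 rac-1-(triisopropylsilyl)pent-4-en-1-yn-3-ol, via lithium acetylide 3 (not isolated)
Conditions: n-BuLi, THF, −78 °C; then 2, −78 → 0 °C; aq. NH4Cl
Reagents that add atoms: none
Why: 1,2-addition of a lithium acetylide to the enal carbonyl at low temperature; the carbinol centre is destroyed in step 2, so the racemate serves.

Step 2
Reactants: 4 rac-1-(triisopropylsilyl)pent-4-en-1-yn-3-ol
Product: 6 ethyl (E)-7-(triisopropylsilyl)hept-4-en-6-ynoate, via mixed ketene acetal 5 (not isolated)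
Conditions: MeC(OEt)3 (6 equiv), EtCO2H (cat.), 140 °C, EtOH distilled off
Reagents that add atoms: triethyl orthoacetate, CC(OCC)(OCC)OCC
Why: Johnson–Claisen rearrangement, in which the chair places the alkynyl group equatorial (axial would clash with the ethoxy group) so the (E)-enyne should form, while the bulky silyl cap blocks the competing propargyl pathway.

Step 3
Reactants: 6 ethyl (E)-7-(triisopropylsilyl)hept-4-en-6-ynoate
Product: 7 (E)-7-(triisopropylsilyl)hept-4-en-6-ynal
Conditions: i-Bu2AlH (1.05 equiv), CH2Cl2, −78 °C; MeOH, then aq. potassium sodium tartrate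
Reagents that add atoms: none
Why: low-temperature partial reduction of an ester to the aldehyde with a dialkylaluminium hydride, to which the silyl enyne is inert.

Step 4
Reactants: 7 (E)-7-(triisopropylsilyl)hept-4-en-6-ynal
Product: 8 (2R,4E)-2-chloro-7-(triisopropylsilyl)hept-4-en-6-ynal
Conditions: NCS (1.2 equiv), 2,5-diphenylpyrrolidine (10 mol %, the enantiomer that gives 2R), CH2Cl2, −30 °C; used crude at once
Reagents that add atoms: N-chlorosuccinimide, O=C1CCC(=O)N1Cl
Why: enamine-mediated organocatalytic α-chlorination of an aldehyde, in which the C2-symmetric amine shields one enamine face and so sets the future C6 centre (R).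

Step 5
Reactants: 9 prop-1-ynylmagnesium bromide
Product: 10 1-chloroprop-1-yne
Conditions: TsCl (1.0 equiv), THF, 0 °C → rt; distilled into cold toluene and used as a stock solution
Reagents that add atoms: 4-methylbenzenesulfonyl chloride, Cc1ccc(cc1)S(=O)(=O)Cl
Why: electrophilic chlorination of a metal acetylide, the sulfonyl chloride acting as a Cl+ donor.

Step 6
Reactants: 10 1-chloroprop-1-yne; 11 (S)-pent-1-en-3-ol
Product: 13 (3R,5E)-3-chlorooct-5-en-2-one, via allyl chlorovinyl ether 12 (not isolated)
Conditions: Ph3PAuCl (3 mol %), AgSbF6 (3 mol %), 10 (2 equiv), toluene, sealed tube, 25 → 80 °C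
Reagents that add atoms: none
Why: Proposed new method: cationic monovalent gold π-activates 1-chloroalkyne 10, the hydroxyl of 11 adds anti at the methyl-bearing carbon (the regiochemistry that gold-catalysed hydration and carboxylic acid addition show for 1-haloalkynes), protodeauration gives (Z)-β-chlorovinyl allyl ether 12, and warming triggers its [3,3] shift; the closest known reaction type is the gold-catalysed intermolecular hydroalkoxylation/Claisen cascade of alkynes with allylic alcohols, so far not shown for 1-chloroalkynes. No ring is closed in this step: O–C9 (as the ketone oxygen) and C10–C11 form through an acyclic six-membered chair transition state, and the oxane closes in step 9. The new C10 centre is controlled by 1,3-chirality transfer from the carbinol carbon of 11: ethyl sits equatorial (giving the 12E alkene) and chlorine, cis to oxygen in 12, sits axial, so (S)-11 should give 10R. The step needs O-addition in preference to alkene addition to the gold–alkyne complex, a single enol ether geometry and no enolisation of the α-chloro ketone; the free hydroxyl as the best nucleophile present, the anti-addition/protodeauration sequence and the neutral, base-free medium should secure these.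

Step 7
Reactants: 13 (3R,5E)-3-chlorooct-5-en-2-one; 8 (2R,4E)-2-chloro-7-(triisopropylsilyl)hept-4-en-6-ynal
Product: 15 (3E,6R,7S,10R,12E)-6,10-dichloro-7-hydroxy-1-(triisopropylsilyl)pentadeca-3,12-dien-1-yn-9-one, via boron enolate 14 (not isolated)
Conditions: Cy2BCl, Et3N, Et2O, −78 °C; then 8, −78 → −20 °C; MeOH, aq. NaH2PO4/Na2HPO4 (pH 7), H2O2, 0 °C
Reagents that add atoms: none
Why: boron aldol reaction in which the bulky Cy2BCl/Et3N pair should enolise kinetically on the unhindered methyl side and the enolate adds to the α-chloro aldehyde through a Zimmerman–Traxler chair in the dipole-minimised Cornforth sense, giving the 6,7-anti chlorohydrin (7S).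

Step 8
Reactants: 15 (3E,6R,7S,10R,12E)-6,10-dichloro-7-hydroxy-1-(triisopropylsilyl)pentadeca-3,12-dien-1-yn-9-one
Product: 16 (3E,6R,7S,9R,10R,12E)-6,10-dichloro-1-(triisopropylsilyl)pentadeca-3,12-dien-1-yne-7,9-diol
Conditions: Et2BOMe, NaBH4, THF–MeOH (4:1), −78 °C; AcOH; MeOH co-evaporation
Reagents that add atoms: none
Why: Narasaka–Prasad reduction, a chelation-controlled process in which boron bridges hydroxyl and ketone and external hydride adds axially, so the new C9 carbinol should be 1,3-syn to C7 (9R) whatever the bias of the α-chloro centre.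

Step 9
Reactants: 16 (3E,6R,7S,9R,10R,12E)-6,10-dichloro-1-(triisopropylsilyl)pentadeca-3,12-dien-1-yne-7,9-diol
Product: 17 (3E,6R,7S,9R,10R,12R,13S)-12-bromo-6,10-dichloro-9,13-epoxy-1-(triisopropylsilyl)pentadec-3-en-1-yn-7-ol
Conditions: TBCO (1.05 equiv), CH2Cl2, −78 → −20 °C
Reagents that add atoms: 2,4,4,6-tetrabromocyclohexa-2,5-dien-1-one, O=C1C(Br)=CC(Br)(Br)C=C1Br
Why: electrophilic bromoetherification in the 6-endo mode, in which Br+ goes to the more electron-rich isolated (12E)-alkene and the C9 hydroxyl opens the bromonium ion anti at C13 (the carbon farther from the electron-withdrawing C10 chlorine) through a chair with the C9 chain equatorial and the C10 chlorine axial, which should set 12R,13S with ethyl and bromine trans-diequatorial and close the oxane ring.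

Step 10
Reactants: 17 (3E,6R,7S,9R,10R,12R,13S)-12-bromo-6,10-dichloro-9,13-epoxy-1-(triisopropylsilyl)pentadec-3-en-1-yn-7-ol
Product: 18 (3E,6R,7S,9R,10R,12R,13S)-12-bromo-6,10-dichloro-9,13-epoxy-1-(triisopropylsilyl)pentadec-3-en-1-yn-7-yl acetate
Conditions: Ac2O, pyridine, DMAP (cat.), CH2Cl2, 0 °C → rt
Reagents that add atoms: acetic anhydride, CC(=O)OC(C)=O
Why: nucleophile-catalysed acylation of the only free hydroxyl, which touches no stereocentre.

Step 11
Reactants: 18 (3E,6R,7S,9R,10R,12R,13S)-12-bromo-6,10-dichloro-9,13-epoxy-1-(triisopropylsilyl)pentadec-3-en-1-yn-7-yl acetate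
Product: 19 (3E,6R,7S,9R,10R,12R,13S)-12-bromo-6,10-dichloro-9,13-epoxypentadec-3-en-1-yn-7-yl acetate
Conditions: Bu4NF, AcOH (1:1), THF, 0 °C
Reagents that add atoms: none
Why: fluoride-induced cleavage of the alkynyl C–Si bond, buffered with acetic acid so that the acetate and the secondary halides should survive.

**Compound list**

1 | ethynyltriisopropylsilane | C#C[Si](C(C)C)(C(C)C)C(C)C | starting material
2 | prop-2-enal (acrolein) | C=CC=O | starting material
3 | lithium (triisopropylsilyl)acetylide | [Li]C#C[Si](C(C)C)(C(C)C)C(C)C | intermediate (not isolated)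
4 | rac-1-(triisopropylsilyl)pent-4-en-1-yn-3-ol | C=CC(O)C#C[Si](C(C)C)(C(C)C)C(C)C | intermediate
5 | rac-3-[(1-ethoxyethenyl)oxy]-1-(triisopropylsilyl)pent-4-en-1-yne | C=CC(OC(=C)OCC)C#C[Si](C(C)C)(C(C)C)C(C)C | intermediate (not isolated)
6 | ethyl (E)-7-(triisopropylsilyl)hept-4-en-6-ynoate | CCOC(=O)CC/C=C/C#C[Si](C(C)C)(C(C)C)C(C)C | intermediate
7 | (E)-7-(triisopropylsilyl)hept-4-en-6-ynal | O=CCC/C=C/C#C[Si](C(C)C)(C(C)C)C(C)C | intermediate
8 | (2R,4E)-2-chloro-7-(triisopropylsilyl)hept-4-en-6-ynal | O=C[C@H](Cl)C/C=C/C#C[Si](C(C)C)(C(C)C)C(C)C | intermediate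
9 | prop-1-ynylmagnesium bromide | CC#C[Mg]Br | starting material
10 | 1-chloroprop-1-yne | CC#CCl | intermediate
11 | (S)-pent-1-en-3-ol | C=C[C@@H](O)CC | starting material
12 | (3S)-3-{[(1Z)-1-chloroprop-1-en-2-yl]oxy}pent-1-ene | C=C[C@@H](O/C(C)=C\Cl)CC | intermediate (not isolated)
13 | (3R,5E)-3-chlorooct-5-en-2-one | CC(=O)[C@H](Cl)C/C=C/CC | intermediate
14 | dicyclohexyl{[(3R,5E)-3-chloroocta-1,5-dien-2-yl]oxy}borane | C=C(OB(C1CCCCC1)C1CCCCC1)[C@H](Cl)C/C=C/CC | intermediate (not isolated)
15 | (3E,6R,7S,10R,12E)-6,10-dichloro-7-hydroxy-1-(triisopropylsilyl)pentadeca-3,12-dien-1-yn-9-one | CC(C)[Si](C(C)C)(C(C)C)C#C/C=C/C[C@@H](Cl)[C@H](CC(=O)[C@H](Cl)C/C=C/CC)O | intermediate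
16 | (3E,6R,7S,9R,10R,12E)-6,10-dichloro-1-(triisopropylsilyl)pentadeca-3,12-dien-1-yne-7,9-diol | CC(C)[Si](C(C)C)(C(C)C)C#C/C=C/C[C@@H](Cl)[C@H](C[C@@H](O)[C@H](Cl)C/C=C/CC)O | intermediate
17 | (3E,6R,7S,9R,10R,12R,13S)-12-bromo-6,10-dichloro-9,13-epoxy-1-(triisopropylsilyl)pentadec-3-en-1-yn-7-ol | CC(C)[Si](C(C)C)(C(C)C)C#C/C=C/C[C@@H](Cl)[C@H](C[C@H]1O[C@@H](CC)[C@H](Br)C[C@H]1Cl)O | intermediate
18 | (3E,6R,7S,9R,10R,12R,13S)-12-bromo-6,10-dichloro-9,13-epoxy-1-(triisopropylsilyl)pentadec-3-en-1-yn-7-yl acetate | CC(C)[Si](C(C)C)(C(C)C)C#C/C=C/C[C@@H](Cl)[C@H](C[C@H]1O[C@@H](CC)[C@H](Br)C[C@H]1Cl)OC(C)=O | intermediate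
19 | (3E,6R,7S,9R,10R,12R,13S)-12-bromo-6,10-dichloro-9,13-epoxypentadec-3-en-1-yn-7-yl acetate (CNP0194255.2) | C#C/C=C/C[C@@H](Cl)[C@H](C[C@H]1O[C@@H](CC)[C@H](Br)C[C@H]1Cl)OC(C)=O | target

**Count and risks**

Total steps: 11. Longest linear sequence: 9 steps (1–4, then 7–11).

Steps most likely to fail:

Step 6 (proposed new method). The process at risk is the chemoselectivity of the gold cycle: addition of the alkene instead of the hydroxyl to the activated chloroalkyne, arrest at the mixed ketal without rearrangement, loss of the volatile alkyne, or acid-promoted enolisation of the α-chloro ketone with loss of configuration at C10. Fallback with known chemistry, setting out from 11 and returning at 13: acylation of 11 with chloroacetyl chloride and pyridine gives (S)-pent-1-en-3-yl 2-chloroacetate F1. Ireland–Claisen rearrangement (LiN(i-Pr)2, Me3SiCl, THF, −78 °C → rt, then aqueous acid) through the same chair, with chlorine cis to the allylic oxygen in the kinetic silyl ketene acetal, should give (2R,4E)-2-chlorohept-4-enoic acid F2. Coupling with MeNHOMe·HCl (EDC·HCl, N-methylmorpholine) gives (2R,4E)-2-chloro-N-methoxy-N-methylhept-4-enamide F3, and MeMgBr (THF, −78 → 0 °C) converts it into 13.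

Step 9. The process at risk is the regioselectivity of ring closure: 5-exo attack of the C9 hydroxyl at C12 in place of 6-endo attack at C13, with minor risks of bromination at the enyne alkene or participation of the C7 hydroxyl. Fallback that changes the approach to closure followed by ring expansion, setting out from 16 and returning at 17: the 5-exo mode is used on purpose (NBS, MeCN, 0 °C) to give the 2,5-trans oxolane (3E,6R,7S,9R,10R,12S,13R)-13-bromo-6,10-dichloro-9,12-epoxy-1-(triisopropylsilyl)pentadec-3-en-1-yn-7-ol F4. ZnBr2 (cat.) in MeNO2 at 40 °C then ionises the secondary bromide with help of the ring oxygen to the bridged bicyclic oxonium ion, and bromide reopens it at C12. This is a double inversion of the known type (2-(1-haloalkyl)oxolane to 3-halooxane) and should converge on the thermodynamically preferred oxane 17.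

Step 7. The process at risk is enolisation toward the chlorine-bearing carbon (loss of regiochemistry, epimerisation at C10, Favorskii-type decomposition) and erosion of the 6,7-anti facial preference. Fallback that makes the C7–C8 bond without any ketone enolate and lets the Claisen cascade join the halves, setting out from 8 and returning at 15: propargylation of 8 with allenylboronic acid pinacol ester (Cornforth-type addition) gives (4S,5R,7E)-5-chloro-10-(triisopropylsilyl)dec-7-ene-1,9-diyn-4-ol F5. Silylation (t-BuMe2SiCl, imidazole) gives tert-butyl{[(4S,5R,7E)-5-chloro-10-(triisopropylsilyl)dec-7-ene-1,9-diyn-4-yl]oxy}dimethylsilane F6, and n-BuLi at −78 °C then TsCl gives the 1-chloroalkyne tert-butyl{[(4S,5R,7E)-1,5-dichloro-10-(triisopropylsilyl)dec-7-ene-1,9-diyn-4-yl]oxy}dimethylsilane F7. The conditions of step 6 with 11 should then give (3E,6R,7S,10R,12E)-7-[(tert-butyldimethylsilyl)oxy]-6,10-dichloro-1-(triisopropylsilyl)pentadeca-3,12-dien-1-yn-9-one F8, and HF·pyridine (THF, 0 °C) releases 15.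

Further compounds
F1 | step 6 | (S)-pent-1-en-3-yl 2-chloroacetate | C=C[C@@H](OC(=O)CCl)CC
F2 | step 6 | (2R,4E)-2-chlorohept-4-enoic acid | OC(=O)[C@H](Cl)C/C=C/CC
F3 | step 6 | (2R,4E)-2-chloro-N-methoxy-N-methylhept-4-enamide | CON(C)C(=O)[C@H](Cl)C/C=C/CC
F4 | step 9 | (3E,6R,7S,9R,10R,12S,13R)-13-bromo-6,10-dichloro-9,12-epoxy-1-(triisopropylsilyl)pentadec-3-en-1-yn-7-ol | CC(C)[Si](C(C)C)(C(C)C)C#C/C=C/C[C@@H](Cl)[C@H](C[C@H]1O[C@H]([C@H](Br)CC)C[C@H]1Cl)O
F5 | step 7 | (4S,5R,7E)-5-chloro-10-(triisopropylsilyl)dec-7-ene-1,9-diyn-4-ol | CC(C)[Si](C(C)C)(C(C)C)C#C/C=C/C[C@@H](Cl)[C@H](CC#C)O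
F6 | step 7 | tert-butyl{[(4S,5R,7E)-5-chloro-10-(triisopropylsilyl)dec-7-ene-1,9-diyn-4-yl]oxy}dimethylsilane | CC(C)[Si](C(C)C)(C(C)C)C#C/C=C/C[C@@H](Cl)[C@H](CC#C)O[Si](C)(C)C(C)(C)C
F7 | step 7 | tert-butyl{[(4S,5R,7E)-1,5-dichloro-10-(triisopropylsilyl)dec-7-ene-1,9-diyn-4-yl]oxy}dimethylsilane | CC(C)[Si](C(C)C)(C(C)C)C#C/C=C/C[C@@H](Cl)[C@H](CC#CCl)O[Si](C)(C)C(C)(C)C
F8 | step 7 | (3E,6R,7S,10R,12E)-7-[(tert-butyldimethylsilyl)oxy]-6,10-dichloro-1-(triisopropylsilyl)pentadeca-3,12-dien-1-yn-9-one | CC(C)[Si](C(C)C)(C(C)C)C#C/C=C/C[C@@H](Cl)[C@H](CC(=O)[C@H](Cl)C/C=C/CC)O[Si](C)(C)C(C)(C)C
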